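**Retrosynthetic overview**
- Sigmoidin A is (2S)-5,7,3',4'-tetrahydroxy-2',5'-diprenylflavanone; the last operation is removal of four MOM groups from the fully assembled flavanone.
- Key disconnection C1'(ring B)–C2(ring C): an enantioselective, dearomatising rhodium-catalysed 1,4-arylation of 5,7-bis(methoxymethoxy)chromone with the fully prenylated ring-B boronic acid. One operation joins all carbon atoms, creates the only stereocentre (C2) and brings ring C to the chromanone oxidation level.
- Enabling feature: ring C of the chromone is a flat 4-pyranone whose O1–C2=C3–C4=O unit is a vinylogous ester. C2, the future stereocentre, is its β-carbon and the only electrophilic sp2 CH, so an aryl–rhodium species can add only there.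
- Ring-B boronic acid: 4-bromocatechol → bis(allyl ether) → double ortho-Claisen rearrangement (O4' to C5', O3' to C2'; the C–Br carbon is the future C1') → MOM protection → cross-metathesis allyl to prenyl → Br/Li/B exchange.
- Ring order: no ring is constructed. Rings A and C are bought together as 5,7-dihydroxychromone, ring B as 4-bromocatechol, and ring C is only dearomatised in the key step.

Key step: step 7

Remark: 4-bromocatechol and 5,7-dihydroxychromone are taken as purchasable; the (S,S) antipode of the diene ligand is assigned by analogy with the facial sense known for cyclic enones, and the (R,R) antipode would be used should the sense prove opposite.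

**Step 1**
Reactants: 1 4-bromocatechol (4-bromobenzene-1,2-diol)
Product: 2 1,2-bis(allyloxy)-4-bromobenzene
Conditions: allyl bromide, K2CO3, acetone, reflux, N2
Reagents that add atoms: allyl bromide, C=CCBr
Why: Williamson ether synthesis; both phenoxide oxygens are alkylated by the unhindered allylic bromide and the aryl bromide is inert.

**Step 2**
Reactants: 2 1,2-bis(allyloxy)-4-bromobenzene
Product: 4 3,6-diallyl-4-bromocatechol, via 2-allyl-6-(allyloxy)-4-bromophenol 3 (not isolated)
Conditions: N,N-diethylaniline, 190 °C, sealed vessel, Ar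
Reagents that add atoms: none
Why: Two successive aromatic Claisen rearrangements ([3,3]-sigmatropic shift, then enol tautomerisation) should give the 3,6-diallyl pattern, because each allyloxy group has exactly one unsubstituted ortho carbon (C6 for O1, C3 for O2), the para carbon of O1 carries the bromine, and a meta electron-withdrawing substituent generally favours migration to the ortho carbon next to it over leakage of the O2 allyl group to the para carbon C5.

**Step 3**
Reactants: 4 3,6-diallyl-4-bromocatechol
Product: 5 1-bromo-3,4-bis(methoxymethoxy)-2,5-di(prop-2-en-1-yl)benzene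
Conditions: NaH, MOMCl, DMF, 0 °C to rt
Reagents that add atoms: chloromethyl methyl ether, COCCl
Why: Williamson-type O-alkylation of the catechol dianion gives the bis-MOM ether, which is stable to organolithiums, to base and to the metathesis catalyst.

**Step 4**
Reactants: 5 1-bromo-3,4-bis(methoxymethoxy)-2,5-di(prop-2-en-1-yl)benzene
Product: 6 1-bromo-3,4-bis(methoxymethoxy)-2,5-bis(3-methylbut-2-en-1-yl)benzene
Conditions: 2-methyl-2-butene (excess, co-solvent), second-generation Grubbs catalyst RuCl2(=CHPh)(PCy3)(H2IMes) (5 mol %), CH2Cl2, 40 °C, sealed tube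
Reagents that add atoms: 2-methyl-2-butene, CC=C(C)C
Why: Olefin cross-metathesis of the two monosubstituted allyl termini with excess 2-methyl-2-butene converts allyl into prenyl, and the trisubstituted product olefins are poor metathesis substrates, so the reaction should stop there.

**Step 5**
Reactants: 6 1-bromo-3,4-bis(methoxymethoxy)-2,5-bis(3-methylbut-2-en-1-yl)benzene
Product: 9 [3,4-bis(methoxymethoxy)-2,5-bis(3-methylbut-2-en-1-yl)phenyl]boronic acid, via the aryllithium 7 (not isolated), via the lithium aryl(triisopropoxy)borate 8 (not isolated)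
Conditions: n-BuLi, THF, −78 °C; B(OiPr)3, −78 °C to 0 °C; sat. aq. NH4Cl
Reagents that add atoms: triisopropyl borate, CC(C)OB(OC(C)C)OC(C)C; water, O
Why: Bromine–lithium exchange at −78 °C is faster than any deprotonation (no free carbon ortho to an OMOM group remains), and electrophilic borylation followed by near-neutral hydrolysis should give the boronic acid without loss of the MOM acetals.

**Step 6**
Reactants: 10 5,7-dihydroxychromone (5,7-dihydroxy-4H-chromen-4-one)
Product: 11 5,7-bis(methoxymethoxy)-4H-chromen-4-one
Conditions: NaH, MOMCl, DMF, 0 °C to rt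
Reagents that add atoms: chloromethyl methyl ether, COCCl
Why: Williamson-type MOM protection of both phenols; NaH is used because the 5-OH is hydrogen-bonded to the C4 carbonyl and a free phenoxide would deactivate the enone in the key step.

**Step 7**
Reactants: 9 [3,4-bis(methoxymethoxy)-2,5-bis(3-methylbut-2-en-1-yl)phenyl]boronic acid; 11 5,7-bis(methoxymethoxy)-4H-chromen-4-one
Product: 12 (2S)-2-[3,4-bis(methoxymethoxy)-2,5-bis(3-methylbut-2-en-1-yl)phenyl]-5,7-bis(methoxymethoxy)-2,3-dihydro-4H-chromen-4-one
Conditions: [RhCl(C2H4)2]2 (2.5 mol %), (S,S)-Ph-bod* [(1S,4S)-2,5-diphenylbicyclo[2.2.2]octa-2,5-diene] (5.5 mol %), aq. KOH (10 mol %), toluene/H2O 10:1, 40 °C; 9 (2 equiv) added in portions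
Reagents that add atoms: none
Why: This is the asymmetric rhodium-catalysed 1,4-addition of an arylboronic acid (Hayashi–Miyaura reaction) applied to a chromone, a known route to flavanones: a hydroxo complex of monovalent rhodium takes the aryl group from 9 by transmetalation, the aryl–rhodium species binds the C2=C3 bond of 11 and inserts it so that C1' bonds to C2, and the oxa-π-allyl rhodium enolate is protonated by water at C3, which regenerates Rh–OH and releases boric acid. No ring is closed; the flat 4-pyranone ring C is dearomatised to the chroman-4-one and the only stereocentre of the target is created in the same event. C2 is controlled by the C2-symmetric diene, whose phenyl groups leave only one face of the coordinated enone open; the (S,S) ligand is expected to deliver the aryl group to the Re face of C2 (the face on which O1, C3 and H run clockwise), which gives (2S). The step needs 1,4- over 1,2-addition (secured by the soft aryl–rhodium nucleophile and the vinylogous-ester character of C4=O), chemoselectivity against the prenyl groups (isolated trisubstituted olefins bind far less well than the chelating diene and the enone, and the ortho-prenyl group could only insert through a disfavoured 4-exo or 5-endo path), and protonation of the enolate before β-aryloxide elimination or base-induced retro-oxa-Michael opening could racemise C2 (secured by water as co-solvent and only catalytic base). The single ortho substituent of 9 slows transmetalation and invites protodeboronation, hence the excess of 9 and its portionwise addition.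

**Step 8**
Reactants: 12 (2S)-2-[3,4-bis(methoxymethoxy)-2,5-bis(3-methylbut-2-en-1-yl)phenyl]-5,7-bis(methoxymethoxy)-2,3-dihydro-4H-chromen-4-one
Product: 13 sigmoidin A, (2S)-2-[3,4-dihydroxy-2,5-bis(3-methylbut-2-en-1-yl)phenyl]-5,7-dihydroxy-2,3-dihydro-4H-chromen-4-one
Conditions: 3 M aq. HCl/MeOH (1:4), 45 °C
Reagents that add atoms: none
Why: Acid-catalysed acetal methanolysis should remove all four MOM groups; dilute HCl in methanol at moderate temperature is the usual end game for prenylated flavanones, is expected to spare the trisubstituted olefins, and does not epimerise C2, which is labile to base and not to mild acid.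

**Compound list**
1 | 4-bromocatechol (4-bromobenzene-1,2-diol) | Oc1ccc(Br)cc1O | starting material
2 | 1,2-bis(allyloxy)-4-bromobenzene | C=CCOc1ccc(Br)cc1OCC=C | intermediate
3 | 2-allyl-6-(allyloxy)-4-bromophenol (mono-rearranged, not isolated) | C=CCOc1cc(Br)cc(CC=C)c1O | intermediate
4 | 3,6-diallyl-4-bromocatechol (4-bromo-3,6-di(prop-2-en-1-yl)benzene-1,2-diol) | C=CCc1cc(Br)c(CC=C)c(O)c1O | intermediate
5 | 1-bromo-3,4-bis(methoxymethoxy)-2,5-di(prop-2-en-1-yl)benzene | C=CCc1cc(Br)c(CC=C)c(OCOC)c1OCOC | intermediate
6 | 1-bromo-3,4-bis(methoxymethoxy)-2,5-bis(3-methylbut-2-en-1-yl)benzene | CC(C)=CCc1cc(Br)c(CC=C(C)C)c(OCOC)c1OCOC | intermediate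
7 | [3,4-bis(methoxymethoxy)-2,5-bis(3-methylbut-2-en-1-yl)phenyl]lithium (not isolated) | [Li]c1cc(CC=C(C)C)c(OCOC)c(OCOC)c1CC=C(C)C | intermediate
8 | lithium [3,4-bis(methoxymethoxy)-2,5-bis(3-methylbut-2-en-1-yl)phenyl]triisopropoxyborate (not isolated) | [Li+].CC(C)O[B-](OC(C)C)(OC(C)C)c1cc(CC=C(C)C)c(OCOC)c(OCOC)c1CC=C(C)C | intermediate
9 | [3,4-bis(methoxymethoxy)-2,5-bis(3-methylbut-2-en-1-yl)phenyl]boronic acid | OB(O)c1cc(CC=C(C)C)c(OCOC)c(OCOC)c1CC=C(C)C | intermediate
10 | 5,7-dihydroxychromone (5,7-dihydroxy-4H-chromen-4-one) | O=c1ccoc2cc(O)cc(O)c12 | starting material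
11 | 5,7-bis(methoxymethoxy)-4H-chromen-4-one | O=c1ccoc2cc(OCOC)cc(OCOC)c12 | intermediate
12 | (2S)-2-[3,4-bis(methoxymethoxy)-2,5-bis(3-methylbut-2-en-1-yl)phenyl]-5,7-bis(methoxymethoxy)-2,3-dihydro-4H-chromen-4-one | CC(C)=CCc1cc([C@@H]2CC(=O)c3c(OCOC)cc(OCOC)cc3O2)c(CC=C(C)C)c(OCOC)c1OCOC | intermediate
13 | sigmoidin A, (2S)-2-[3,4-dihydroxy-2,5-bis(3-methylbut-2-en-1-yl)phenyl]-5,7-dihydroxy-2,3-dihydro-4H-chromen-4-one | CC(C)=CCc1cc([C@@H]2CC(=O)c3c(O)cc(O)cc3O2)c(CC=C(C)C)c(O)c1O | target

**Step count**
Total: 8 steps. Longest linear sequence: 7 steps (steps 1, 2, 3, 4, 5, 7, 8); step 6 is the one-step side branch.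

**Steps most likely to fail, with fallbacks**

Step 7. The insertion of the ortho-prenyl aryl–rhodium species into the electron-rich chromone may be slow, so that protodeboronation wins, or the facial discrimination by the diene may be insufficient. The fallback sets out from 9 and 11 and comes back at 12; it moves the stereocontrol from the bond formation to a later kinetic resolution. The two fragments are joined without chiral ligand by the more active catalyst [Rh(OH)(cod)]2 (dioxane/H2O, 50 °C), which should give the racemic tetra-MOM flavanone F1. Kinetic resolution of F1 by asymmetric transfer hydrogenation, a known way to enantiopure flavanones (RuCl(p-cymene)(TsDPEN) in the antipode that reduces the (2R)-ketone faster, HCO2H/Et3N, EtOAc, rt, stopped near half conversion), should turn the unwanted enantiomer into the cis-(2R,4R)-flavan-4-ol F2 and leave the (2S)-ketone 12, which is separated by chromatography.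

Step 2. The O2 allyl group may leak to the para carbon C5 (ipso attack at C1 followed by a Cope shift), giving regioisomers that are hard to separate, and the prolonged heating may cause decomposition. The fallback sets out from 1 and comes back at 5; it blocks both para carbons before the rearrangement. Bromination of 1 (Br2, AcOH, rt) should give 4,5-dibromocatechol F3, and allyl bromide/K2CO3 then gives 1,2-bis(allyloxy)-4,5-dibromobenzene F4. Heating as in step 2 gives, by way of the mono-rearranged 2-allyl-6-(allyloxy)-3,4-dibromophenol F5, 3,6-diallyl-4,5-dibromocatechol F6, now the only possible outcome because each para carbon bears bromine. NaH/MOMCl gives the bis-MOM ether 1,2-dibromo-4,5-bis(methoxymethoxy)-3,6-di(prop-2-en-1-yl)benzene F7. A single bromine–magnesium exchange (i-PrMgCl·LiCl, 1 equiv, THF, −15 °C, where an ortho-bromo aryl magnesium species is stable) gives the aryl magnesium chloride F8, and a methanol quench gives 5; the dibromide is symmetric, so either bromine leads to the same compound.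

Step 8. A prenyl group may cyclise under acid onto its neighbouring free phenol (2,2-dimethylchroman formation), or HCl or methanol may add across the trisubstituted olefins. The fallback sets out from 5 and 11 and comes back at 13; it raises the allyl termini to prenyl only after the acid step. Bromine–lithium exchange on 5 (n-BuLi, THF, −78 °C) gives the diallyl aryllithium F9, B(OiPr)3 gives the lithium triisopropoxyborate F10, and aqueous NH4Cl gives the diallyl boronic acid F11. The rhodium-catalysed addition of step 7 to 11 should give the (2S)-diallyl tetra-MOM flavanone F12. HCl/MeOH as in step 8 gives the (2S)-2',5'-diallyl-5,7,3',4'-tetrahydroxyflavanone F13, whose monosubstituted olefins cannot form tertiary cations. A final cross-metathesis with 2-methyl-2-butene (second-generation Grubbs catalyst RuCl2(=CHPh)(PCy3)(H2IMes), CH2Cl2/THF, 40 °C), a reaction that tolerates free phenols, then gives 13.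

**Further compounds**
F1 | step 7 | racemic 2-[3,4-bis(methoxymethoxy)-2,5-bis(3-methylbut-2-en-1-yl)phenyl]-5,7-bis(methoxymethoxy)-2,3-dihydro-4H-chromen-4-one | CC(C)=CCc1cc(C2CC(=O)c3c(OCOC)cc(OCOC)cc3O2)c(CC=C(C)C)c(OCOC)c1OCOC
F2 | step 7 | (2R,4R)-2-[3,4-bis(methoxymethoxy)-2,5-bis(3-methylbut-2-en-1-yl)phenyl]-5,7-bis(methoxymethoxy)-3,4-dihydro-2H-chromen-4-ol (cis) | CC(C)=CCc1cc([C@H]2C[C@@H](O)c3c(OCOC)cc(OCOC)cc3O2)c(CC=C(C)C)c(OCOC)c1OCOC
F3 | step 2 | 4,5-dibromocatechol (4,5-dibromobenzene-1,2-diol) | Oc1cc(Br)c(Br)cc1O
F4 | step 2 | 1,2-bis(allyloxy)-4,5-dibromobenzene | C=CCOc1cc(Br)c(Br)cc1OCC=C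
F5 | step 2 | 2-allyl-6-(allyloxy)-3,4-dibromophenol | C=CCOc1cc(Br)c(Br)c(CC=C)c1O
F6 | step 2 | 3,6-diallyl-4,5-dibromocatechol | C=CCc1c(Br)c(Br)c(CC=C)c(O)c1O
F7 | step 2 | 1,2-dibromo-4,5-bis(methoxymethoxy)-3,6-di(prop-2-en-1-yl)benzene | C=CCc1c(Br)c(Br)c(CC=C)c(OCOC)c1OCOC
F8 | step 2 | [2-bromo-4,5-bis(methoxymethoxy)-3,6-di(prop-2-en-1-yl)phenyl]magnesium chloride | C=CCc1c(Br)c([Mg]Cl)c(CC=C)c(OCOC)c1OCOC
F9 | step 8 | [3,4-bis(methoxymethoxy)-2,5-di(prop-2-en-1-yl)phenyl]lithium | [Li]c1cc(CC=C)c(OCOC)c(OCOC)c1CC=C
F10 | step 8 | lithium [3,4-bis(methoxymethoxy)-2,5-di(prop-2-en-1-yl)phenyl]triisopropoxyborate | [Li+].CC(C)O[B-](OC(C)C)(OC(C)C)c1cc(CC=C)c(OCOC)c(OCOC)c1CC=C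
F11 | step 8 | [3,4-bis(methoxymethoxy)-2,5-di(prop-2-en-1-yl)phenyl]boronic acid | OB(O)c1cc(CC=C)c(OCOC)c(OCOC)c1CC=C
F12 | step 8 | (2S)-2-[3,4-bis(methoxymethoxy)-2,5-di(prop-2-en-1-yl)phenyl]-5,7-bis(methoxymethoxy)-2,3-dihydro-4H-chromen-4-one | C=CCc1cc([C@@H]2CC(=O)c3c(OCOC)cc(OCOC)cc3O2)c(CC=C)c(OCOC)c1OCOC
F13 | step 8 | (2S)-2-[3,4-dihydroxy-2,5-di(prop-2-en-1-yl)phenyl]-5,7-dihydroxy-2,3-dihydro-4H-chromen-4-one | C=CCc1cc([C@@H]2CC(=O)c3c(O)cc(O)cc3O2)c(CC=C)c(O)c1O
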